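## Retrosynthetic overview

1. The target is reached by hydrogenolysis and desilylation of a protected trans-3,4-dibenzyl lactone. That lactone comes from a 3-benzoyl-4-(arylmethyl)butyrolactone by C-benzylation with the ring-A benzyl bromide and retro-Claisen loss of the benzoyl group.
2. Key disconnection: the lactone bonds O1–C5 and C2–C3 are cut, which removes O1–C2(=O) as CO2 and leaves a trans-2-(arylmethyl)cyclopropyl phenyl ketone. Forward, this is a MgI2-mediated, strain-releasing formal (3+2) addition of the cyclopropane σ bond across a C=O of CO2.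
3. Enabling feature: in the oxolan-2-one ring, C3–C4–C5 is a three-carbon unit with 1,3-related termini. C5 is an unsubstituted CH2 (site for SN2 opening), C3 is the enolisable α-carbon (nucleophilic once it carries an acyl group, and free to settle trans afterwards), C4 is the stereocentre that is not touched, and O1–C2 is a CO2 unit.
4. The cyclopropane comes from asymmetric Ru-carbene cyclopropanation of the eugenol-type allyl group, followed by PhMgBr. The anti-1,3-diol side chain comes from a Mg-catalysed anti-aldol of an arylacetyl oxazolidinone with O-benzylvanillin, followed by LiBH4.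
5. Ring order: cyclopropane (temporary, step 9), then γ-butyrolactone (step 11). No other ring is made.

Key step: step 11

**Remark (assumption).** The antipode of the oxazolidinone (steps 4–5) is assigned from the accepted model: chelated Z-enolate attacked anti to the 4-benzyl group. The Ru catalyst (step 9) is to be whichever antipode directs carbene transfer to the alkene face that gives the 2R ring carbon. If the model does not hold on these substrates, the antipodal reagent would be used and the route stays the same.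

**Shorthand used in names.** S = (1R,2R)-1-[4-(benzyloxy)-3-methoxyphenyl]-1,3-bis(tert-butyldimethylsilyloxy)propan-2-yl. ArB = 4-(benzyloxy)-3-methoxy-5-S-phenyl.

## Route

Step 1
Reactants: 1 5-allyl-2-hydroxy-3-methoxybenzaldehyde
Product: 2 5-allyl-2-(benzyloxy)-3-methoxybenzaldehyde
Conditions: BnBr, K2CO3, DMF, 50 °C
Reagents that add atoms: benzyl bromide, BrCc1ccccc1
Why: Williamson etherification of the phenol, which protects it as a benzyl ether that lasts until the final hydrogenolysis.

Step 2
Reactants: 2 5-allyl-2-(benzyloxy)-3-methoxybenzaldehyde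
Product: 3 5-allyl-2-(benzyloxy)-1-methoxy-3-(2-methoxyethenyl)benzene (E/Z mixture)
Conditions: MeOCH2PPh3Cl, KOt-Bu, THF, 0 °C to rt
Reagents that add atoms: (methoxymethyl)triphenylphosphonium chloride, COC[P+](c1ccccc1)(c1ccccc1)c1ccccc1.[Cl-]
Why: Wittig methoxymethylenation homologates the aldehyde by one carbon, and the alkene geometry is irrelevant because it is lost in step 3.

Step 3
Reactants: 3 5-allyl-2-(benzyloxy)-1-methoxy-3-(2-methoxyethenyl)benzene
Product: 5 2-[5-allyl-2-(benzyloxy)-3-methoxyphenyl]acetic acid, via arylacetaldehyde 4 (not isolated)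
Conditions: 2 M HCl, THF, rt; then NaH2PO4 buffer, 2-methyl-2-butene (excess), NaClO2, t-BuOH/H2O, 0 °C
Reagents that add atoms: water, O; sodium chlorite, [Na+].[O-]Cl=O
Why: Acid hydrolysis of the enol ether gives the sensitive arylacetaldehyde, which is oxidised at once by Pinnick oxidation while the excess trisubstituted alkene scavenges HOCl and so spares the allyl group and the arene.

Step 4
Reactants: 5 2-[5-allyl-2-(benzyloxy)-3-methoxyphenyl]acetic acid; 6 (R)-4-benzyloxazolidin-2-one
Product: 7 (R)-3-{2-[5-allyl-2-(benzyloxy)-3-methoxyphenyl]acetyl}-4-benzyloxazolidin-2-one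
Conditions: PivCl, Et3N, THF, −20 °C; then LiCl, 6, rt
Reagents that add atoms: none
Why: N-acylation of the oxazolidinone through the mixed pivalic anhydride, the standard entry to auxiliary-based aldol chemistry.

Step 5
Reactants: 7 the arylacetyl imide; 8 4-(benzyloxy)-3-methoxybenzaldehyde
Product: 10 (4R)-4-benzyl-3-[(2S,3R)-2-[5-allyl-2-(benzyloxy)-3-methoxyphenyl]-3-[4-(benzyloxy)-3-methoxyphenyl]-3-hydroxypropanoyl]oxazolidin-2-one (anti), via TMS ether 9 (not isolated)
Conditions: MgCl2 (20 mol %), Et3N, TMSCl, EtOAc, rt; then citric acid, MeOH, rt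
Reagents that add atoms: none
Why: Magnesium-halide-catalysed Evans-type direct anti-aldol, in which soft enolisation gives the chelated Z magnesium enolate, the aldehyde adds on the face away from the auxiliary benzyl group to set C-2 (S) and C-3 (R) anti, and O-silylation by TMSCl makes the addition irreversible and turns over the metal.

Step 6
Reactants: 10 the anti-aldol adduct
Product: 11 (1R,2R)-2-[5-allyl-2-(benzyloxy)-3-methoxyphenyl]-1-[4-(benzyloxy)-3-methoxyphenyl]propane-1,3-diol
Conditions: LiBH4, THF/MeOH, 0 °C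
Reagents that add atoms: none
Why: Reductive cleavage of the N-acyl oxazolidinone by borohydride gives the primary alcohol without touching either stereocentre and returns the auxiliary.

Step 7
Reactants: 11 the anti-1,3-diol
Product: 12 3-ArB-prop-1-ene (the bis-TBS ether of 11)
Conditions: TBSCl, imidazole, DMF, rt
Reagents that add atoms: tert-butyldimethylsilyl chloride, CC(C)(C)[Si](C)(C)Cl
Why: Silylation masks both hydroxyl groups against carbene O–H insertion, Grignard and enolate chemistry, and the silyl ethers can later be removed by fluoride without acid at the p-alkoxybenzylic carbinol.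

Step 8
Reactants: 13 2-bromo-N-methoxy-N-methylacetamide
Product: 14 2-diazo-N-methoxy-N-methylacetamide
Conditions: TsNHNHTs, DBU, THF, 0 °C
Reagents that add atoms: N,N'-ditosylhydrazine, Cc1ccc(cc1)S(=O)(=O)NNS(=O)(=O)c1ccc(C)cc1
Why: N-alkylation of the ditosylhydrazine by the α-bromo amide followed by base-induced loss of two sulfinates is an established route to acceptor diazoacetamides.

Step 9
Reactants: 12 3-ArB-prop-1-ene; 14 2-diazo-N-methoxy-N-methylacetamide
Product: 15 (1S,2R)-2-(ArB-methyl)-N-methoxy-N-methylcyclopropane-1-carboxamide (trans)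
Conditions: chiral Ru(II)–Pheox-type catalyst (the antipode that gives 15; 3 mol %), CH2Cl2, rt, slow addition of 14
Reagents that add atoms: none
Why: Ru(II)–Pheox-catalysed asymmetric cyclopropanation of a terminal olefin with a diazo Weinreb amide, in which the catalyst selects the alkene face to set the ring carbon C-2 (R), the future lactone C-4, and gives the trans ring.

Step 10
Reactants: 15 the cyclopropyl Weinreb amide
Product: 16 phenyl [(1S,2R)-2-(ArB-methyl)cyclopropyl] ketone
Conditions: PhMgBr, THF, 0 °C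
Reagents that add atoms: phenylmagnesium bromide, Br[Mg]c1ccccc1
Why: Weinreb ketone synthesis stops at the ketone through the chelated tetrahedral intermediate and installs the non-enolisable benzoyl group that activates the cyclopropane.

Step 11
Reactants: 16 phenyl [(1S,2R)-2-(ArB-methyl)cyclopropyl] ketone; 17 carbon dioxide
Product: 20 (3S,4R)-3-benzoyl-4-(ArB-methyl)oxolan-2-one (trans shown; C-3 labile), via iodo-enolate 18 (not isolated), via keto-carboxylate 19 (not isolated)
Conditions: MgI2 (1.5 equiv), i-Pr2NEt (3 equiv), CO2 (10 bar), THF, 40 °C; then cold aq. citric acid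
Reagents that add atoms: none
Why: Proposed new method: iodide opens the benzoyl-activated cyclopropane at its unsubstituted CH2 in a Mg(II)-assisted homo-conjugate SN2 addition to give the γ-iodo magnesium enolate 18, which C-carboxylates with CO2 to 19, and the carboxylate oxygen then displaces the primary iodide (5-exo-tet) to close the lactone and release iodide, so that the net change is a formal (3+2) cycloaddition of the strained C–C σ bond across one C=O of CO2. The closest known reactions are the MgI2-mediated formal (3+2) ring expansion of carbonyl-activated cyclopropanes with imines, which runs through the same iodo-enolate, and the MgX2/amine carboxylation of ketone enolates with CO2; the halide-induced decarboxylative contraction of α-acyl-γ-butyrolactones to acylcyclopropanes at high temperature is the same pathway run backwards. The forward direction is favoured here by ring strain, CO2 pressure, moderate temperature and capture of the acidic β-keto lactone as its magnesium chelate by the amine base. The only ring closed is the lactone, by 5-exo-tet O-alkylation. The ring stereocentre C-4 keeps the (R) configuration of the cyclopropane because only the C(acyl)–CH2 bond is cleaved, while C-3 is a labile β-dicarbonyl centre that is fixed later. The step needs iodide attack at CH2 and not at the substituted ring carbon, which is secured by the primary versus hindered secondary nature of the two sites (the secondary one has no cation-stabilising group) under soft, weakly Lewis acidic conditions; it also needs carboxylation and lactonisation to outrun enolate O-alkylation to a dihydrofuran, which excess CO2 and the tight magnesium enolate favour.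

Step 12
Reactants: 21 [4-(benzyloxy)-3-methoxyphenyl]methanol
Product: 22 1-(benzyloxy)-4-(bromomethyl)-2-methoxybenzene
Conditions: PBr3, Et2O, 0 °C
Reagents that add atoms: phosphorus tribromide, BrP(Br)Br
Why: Standard conversion of a benzylic alcohol into the bromide, used fresh because of its reactivity.

Step 13
Reactants: 20 (3S,4R)-3-benzoyl-4-(ArB-methyl)oxolan-2-one; 22 1-(benzyloxy)-4-(bromomethyl)-2-methoxybenzene
Product: 24 (3R,4R)-3-[4-(benzyloxy)-3-methoxybenzyl]-4-(ArB-methyl)oxolan-2-one (trans), via C-benzylated keto-lactone 23 (not isolated)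
Conditions: K2CO3, DMF, rt; then NaOMe (0.3 equiv), MeOH, 0 °C to rt; AcOH quench
Reagents that add atoms: none
Why: C-alkylation of the β-keto lactone enolate anti to the C-4 substituent gives the quaternary, non-enolisable ketone 23, and methoxide then removes the benzoyl group by retro-Claisen cleavage as methyl benzoate, after which the lactone α-centre equilibrates under the alkoxide to the thermodynamically preferred trans (3R) configuration.

Step 14
Reactants: 24 the bis-TBS tri-O-benzyl lactone
Product: 25 (3R,4R)-3-[4-(benzyloxy)-3-methoxybenzyl]-4-{[4-(benzyloxy)-3-[(1R,2R)-1-[4-(benzyloxy)-3-methoxyphenyl]-1,3-dihydroxypropan-2-yl]-5-methoxyphenyl]methyl}oxolan-2-one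
Conditions: TBAF, AcOH (1:1), THF, rt
Reagents that add atoms: none
Why: Buffered fluoride desilylation frees both hydroxyl groups without acid at the ionisable benzylic carbinol and without base-induced epimerisation or opening of the lactone.

Step 15
Reactants: 25 the tri-O-benzyl diol lactone
Product: 26 (3R,4R)-4-{[4-hydroxy-3-[(1R,2R)-1,3-dihydroxy-1-(4-hydroxy-3-methoxyphenyl)propan-2-yl]-5-methoxyphenyl]methyl}-3-[(4-hydroxy-3-methoxyphenyl)methyl]oxolan-2-one (target)
Conditions: H2 (1 atm), 10% Pd/C, EtOAc/EtOH, rt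
Reagents that add atoms: none
Why: Neutral hydrogenolysis cleaves the three aryl benzyl ethers faster than the secondary benzylic C–OH bond, so the final step is run without acid or base on the phenolic product.

## Compound list

1 | 5-allyl-2-hydroxy-3-methoxybenzaldehyde (catalogue compound; the ortho-formyl derivative of eugenol) | C=CCc1cc(C=O)c(O)c(OC)c1 | starting material
2 | 5-allyl-2-(benzyloxy)-3-methoxybenzaldehyde | C=CCc1cc(C=O)c(OCc2ccccc2)c(OC)c1 | intermediate
3 | 5-allyl-2-(benzyloxy)-1-methoxy-3-(2-methoxyethenyl)benzene (E/Z) | C=CCc1cc(C=COC)c(OCc2ccccc2)c(OC)c1 | intermediate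
4 | 2-[5-allyl-2-(benzyloxy)-3-methoxyphenyl]acetaldehyde | C=CCc1cc(CC=O)c(OCc2ccccc2)c(OC)c1 | intermediate
5 | 2-[5-allyl-2-(benzyloxy)-3-methoxyphenyl]acetic acid | C=CCc1cc(CC(=O)O)c(OCc2ccccc2)c(OC)c1 | intermediate
6 | (R)-4-benzyloxazolidin-2-one | O=C1N[C@H](Cc2ccccc2)CO1 | starting material
7 | (R)-3-{2-[5-allyl-2-(benzyloxy)-3-methoxyphenyl]acetyl}-4-benzyloxazolidin-2-one | C=CCc1cc(CC(=O)N2[C@H](Cc3ccccc3)COC2=O)c(OCc2ccccc2)c(OC)c1 | intermediate
8 | 4-(benzyloxy)-3-methoxybenzaldehyde | O=Cc1ccc(OCc2ccccc2)c(OC)c1 | starting material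
9 | O-trimethylsilyl ether of 10 | C=CCc1cc([C@H](C(=O)N2[C@H](Cc3ccccc3)COC2=O)[C@@H](O[Si](C)(C)C)c2ccc(OCc3ccccc3)c(OC)c2)c(OCc2ccccc2)c(OC)c1 | intermediate
10 | (4R)-4-benzyl-3-[(2S,3R)-2-[5-allyl-2-(benzyloxy)-3-methoxyphenyl]-3-[4-(benzyloxy)-3-methoxyphenyl]-3-hydroxypropanoyl]oxazolidin-2-one | C=CCc1cc([C@H](C(=O)N2[C@H](Cc3ccccc3)COC2=O)[C@@H](O)c2ccc(OCc3ccccc3)c(OC)c2)c(OCc2ccccc2)c(OC)c1 | intermediate
11 | (1R,2R)-2-[5-allyl-2-(benzyloxy)-3-methoxyphenyl]-1-[4-(benzyloxy)-3-methoxyphenyl]propane-1,3-diol | C=CCc1cc([C@H](CO)[C@@H](O)c2ccc(OCc3ccccc3)c(OC)c2)c(OCc2ccccc2)c(OC)c1 | intermediate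
12 | 3-ArB-prop-1-ene (bis-TBS ether of 11) | C=CCc1cc([C@H](CO[Si](C)(C)C(C)(C)C)[C@@H](O[Si](C)(C)C(C)(C)C)c2ccc(OCc3ccccc3)c(OC)c2)c(OCc2ccccc2)c(OC)c1 | intermediate
13 | 2-bromo-N-methoxy-N-methylacetamide | CON(C)C(=O)CBr | starting material
14 | 2-diazo-N-methoxy-N-methylacetamide | CON(C)C(=O)C=[N+]=[N-] | intermediate
15 | (1S,2R)-2-(ArB-methyl)-N-methoxy-N-methylcyclopropane-1-carboxamide | CON(C)C(=O)[C@H]1C[C@@H]1Cc1cc([C@H](CO[Si](C)(C)C(C)(C)C)[C@@H](O[Si](C)(C)C(C)(C)C)c2ccc(OCc3ccccc3)c(OC)c2)c(OCc2ccccc2)c(OC)c1 | intermediate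
16 | phenyl [(1S,2R)-2-(ArB-methyl)cyclopropyl] ketone | O=C(c1ccccc1)[C@H]1C[C@@H]1Cc1cc([C@H](CO[Si](C)(C)C(C)(C)C)[C@@H](O[Si](C)(C)C(C)(C)C)c2ccc(OCc3ccccc3)c(OC)c2)c(OCc2ccccc2)c(OC)c1 | intermediate
17 | carbon dioxide | O=C=O | starting material
18 | iodomagnesium enolate of (3R)-4-iodo-3-(ArB-methyl)-1-phenylbutan-1-one | I[Mg]OC(c1ccccc1)=C[C@H](CI)Cc1cc([C@H](CO[Si](C)(C)C(C)(C)C)[C@@H](O[Si](C)(C)C(C)(C)C)c2ccc(OCc3ccccc3)c(OC)c2)c(OCc2ccccc2)c(OC)c1 | intermediate
19 | iodomagnesium (3R)-2-benzoyl-4-iodo-3-(ArB-methyl)butanoate | O=C(O[Mg]I)C(C(=O)c1ccccc1)[C@H](CI)Cc1cc([C@H](CO[Si](C)(C)C(C)(C)C)[C@@H](O[Si](C)(C)C(C)(C)C)c2ccc(OCc3ccccc3)c(OC)c2)c(OCc2ccccc2)c(OC)c1 | intermediate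
20 | (3S,4R)-3-benzoyl-4-(ArB-methyl)oxolan-2-one | O=C(c1ccccc1)[C@H]1C(=O)OC[C@@H]1Cc1cc([C@H](CO[Si](C)(C)C(C)(C)C)[C@@H](O[Si](C)(C)C(C)(C)C)c2ccc(OCc3ccccc3)c(OC)c2)c(OCc2ccccc2)c(OC)c1 | intermediate
21 | [4-(benzyloxy)-3-methoxyphenyl]methanol | OCc1ccc(OCc2ccccc2)c(OC)c1 | starting material
22 | 1-(benzyloxy)-4-(bromomethyl)-2-methoxybenzene | BrCc1ccc(OCc2ccccc2)c(OC)c1 | intermediate
23 | (3R,4R)-3-benzoyl-3-[4-(benzyloxy)-3-methoxybenzyl]-4-(ArB-methyl)oxolan-2-one | COc1cc(C[C@@]2(C(=O)c3ccccc3)C(=O)OC[C@@H]2Cc2cc(OC)c(OCc3ccccc3)c([C@H](CO[Si](C)(C)C(C)(C)C)[C@@H](O[Si](C)(C)C(C)(C)C)c3ccc(OCc4ccccc4)c(OC)c3)c2)ccc1OCc1ccccc1 | intermediate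
24 | (3R,4R)-3-[4-(benzyloxy)-3-methoxybenzyl]-4-(ArB-methyl)oxolan-2-one | COc1cc(C[C@H]2C(=O)OC[C@@H]2Cc2cc(OC)c(OCc3ccccc3)c([C@H](CO[Si](C)(C)C(C)(C)C)[C@@H](O[Si](C)(C)C(C)(C)C)c3ccc(OCc4ccccc4)c(OC)c3)c2)ccc1OCc1ccccc1 | intermediate
25 | (3R,4R)-3-[4-(benzyloxy)-3-methoxybenzyl]-4-{[4-(benzyloxy)-3-[(1R,2R)-1-[4-(benzyloxy)-3-methoxyphenyl]-1,3-dihydroxypropan-2-yl]-5-methoxyphenyl]methyl}oxolan-2-one | COc1cc(C[C@H]2C(=O)OC[C@@H]2Cc2cc(OC)c(OCc3ccccc3)c([C@H](CO)[C@@H](O)c3ccc(OCc4ccccc4)c(OC)c3)c2)ccc1OCc1ccccc1 | intermediate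
26 | (3R,4R)-4-{[4-hydroxy-3-[(1R,2R)-1,3-dihydroxy-1-(4-hydroxy-3-methoxyphenyl)propan-2-yl]-5-methoxyphenyl]methyl}-3-[(4-hydroxy-3-methoxyphenyl)methyl]oxolan-2-one | COc1cc(C[C@H]2C(=O)OC[C@@H]2Cc2cc(OC)c(O)c([C@H](CO)[C@@H](O)c3ccc(O)c(OC)c3)c2)ccc1O | target

## Step count and risks

Total step count: 15. Longest linear sequence: 13 steps (1–7, 9–11, 13–15, from compound 1).

**Step 11 (proposed new method).** The cyclopropane may fail to open under MgI2 at a useful rate. Iodide may attack the substituted ring carbon and so give the regioisomeric lactone. The iodo-enolate may close through oxygen to a dihydrofuran before it is carboxylated. The CO2 uptake may also simply be reversed on work-up. The fallback uses known chemistry and sets out from alkene 12. A (2+2) cycloaddition with dichloroketene (Cl3CCOCl, Zn–Cu, POCl3, Et2O) would give 2,2-dichloro-3-(ArB-methyl)cyclobutan-1-one F1. Dechlorination with Zn in AcOH would give the prochiral 3-(ArB-methyl)cyclobutan-1-one F2. An enantioselective Baeyer–Villiger oxidation (a Baeyer–Villiger monooxygenase, or a chiral acid catalyst with H2O2) would give (R)-4-(ArB-methyl)oxolan-2-one F3. Its lithium enolate (LDA, THF, −78 °C) would be alkylated by bromide 22 anti to the C-4 substituent, which returns to the route at compound 24.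

**Step 9.** The unactivated, remote terminal alkene may react sluggishly with the Ru carbene, so that carbene dimerisation wins. The facial selectivity may also be poor, giving C-2 epimers that cannot be separated from the remote stereocentres. The fallback sets out from alkene 12. Cross-metathesis with 1-phenylprop-2-en-1-one (second-generation ruthenium benzylidene catalyst, CH2Cl2, 40 °C) would give (E)-4-ArB-1-phenylbut-2-en-1-one F4. A catalytic asymmetric Corey–Chaykovsky cyclopropanation (dimethyloxosulfonium methylide, chiral lanthanum–lithium biaryloxide catalyst, NaI) would then close the trans ring and return to the route at compound 16, which makes steps 8–10 unnecessary.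

**Step 5.** The anti selectivity may erode through retro-aldol equilibration of the α-aryl aldolate before silylation, and the electron-rich aldehyde may convert poorly. The fallback sets out from acid 5 and replaces the auxiliary aldol by a reduction with dynamic kinetic resolution. Esterification (MeI, K2CO3) would give methyl 2-[5-allyl-2-(benzyloxy)-3-methoxyphenyl]acetate F5. C-acylation of its lithium enolate with 4-(benzyloxy)-3-methoxybenzoyl chloride would give the racemic, configurationally labile methyl 2-[5-allyl-2-(benzyloxy)-3-methoxyphenyl]-3-[4-(benzyloxy)-3-methoxyphenyl]-3-oxopropanoate F6. Reduction under dynamic kinetic resolution (a ketoreductase selected by screening, with cofactor recycling) would give methyl (2S,3R)-2-[5-allyl-2-(benzyloxy)-3-methoxyphenyl]-3-[4-(benzyloxy)-3-methoxyphenyl]-3-hydroxypropanoate F7. LiBH4 reduction of the ester returns to the route at diol 11.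

Further compounds
F1 | step 11 | 2,2-dichloro-3-(ArB-methyl)cyclobutan-1-one | O=C1CC(Cc2cc([C@H](CO[Si](C)(C)C(C)(C)C)[C@@H](O[Si](C)(C)C(C)(C)C)c3ccc(OCc4ccccc4)c(OC)c3)c(OCc3ccccc3)c(OC)c2)C1(Cl)Cl
F2 | step 11 | 3-(ArB-methyl)cyclobutan-1-one | O=C1CC(Cc2cc([C@H](CO[Si](C)(C)C(C)(C)C)[C@@H](O[Si](C)(C)C(C)(C)C)c3ccc(OCc4ccccc4)c(OC)c3)c(OCc3ccccc3)c(OC)c2)C1
F3 | step 11 | (R)-4-(ArB-methyl)oxolan-2-one | O=C1OC[C@@H](C1)Cc1cc([C@H](CO[Si](C)(C)C(C)(C)C)[C@@H](O[Si](C)(C)C(C)(C)C)c2ccc(OCc3ccccc3)c(OC)c2)c(OCc2ccccc2)c(OC)c1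
F4 | step 9 | (E)-4-ArB-1-phenylbut-2-en-1-one | O=C(/C=C/Cc1cc([C@H](CO[Si](C)(C)C(C)(C)C)[C@@H](O[Si](C)(C)C(C)(C)C)c2ccc(OCc3ccccc3)c(OC)c2)c(OCc2ccccc2)c(OC)c1)c1ccccc1
F5 | step 5 | methyl 2-[5-allyl-2-(benzyloxy)-3-methoxyphenyl]acetate | C=CCc1cc(CC(=O)OC)c(OCc2ccccc2)c(OC)c1
F6 | step 5 | methyl 2-[5-allyl-2-(benzyloxy)-3-methoxyphenyl]-3-[4-(benzyloxy)-3-methoxyphenyl]-3-oxopropanoate (racemic) | C=CCc1cc(C(C(=O)OC)C(=O)c2ccc(OCc3ccccc3)c(OC)c2)c(OCc2ccccc2)c(OC)c1
F7 | step 5 | methyl (2S,3R)-2-[5-allyl-2-(benzyloxy)-3-methoxyphenyl]-3-[4-(benzyloxy)-3-methoxyphenyl]-3-hydroxypropanoate | C=CCc1cc([C@H](C(=O)OC)[C@@H](O)c2ccc(OCc3ccccc3)c(OC)c2)c(OCc2ccccc2)c(OC)c1
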